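(Readings and results were computed with constants of no real substance; scatter was added.)

The molar day, substrate charge multiplied by time, is the unit in which to compare these flasks.

the same everywhere: gas 160 mM (held)
- birch: substrate 0.70 M; run made earlier
- oak: substrate 1.1 M; run made earlier
- flask: substrate 0.50 M; time 3.0 d

| run | time / d | product / % | substrate / % |
|---|---|---|---|
| birch | 0.833 | 76.2 | 24.6 |
| birch | 1.67 | 86.8 | 10.9 |
| birch | 2.50 | 91.9 | 8.0 |
| birch | 4.00 | 95.3 | 3.9 |
| oak | 0.417 | 63.1 | 35.0 |
| oak | 1.25 | 89.6 | 12.7 |
| oak | 2.50 | 94.8 | 4.9 |
| oak | 4.00 | 97.8 | 1.8 |

(standard deviation of a reading: 1 percentage point)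

- at the start none of the gas is in solution

1. the product in the flask at 3.0 d, as a percentage of the substrate charged
2. the substrate in the flask at 3.0 d, as a percentage of the substrate charged
3. concentration of coupling partner at 3.0 d, in M

The flask looks nearly like birch at its third reading: it has less substrate but more time. Late substrate readings are the ones to watch, so the reckoning uses the fraction left. Birch gives 6.57 /M/d at 2.50 d and oak gives 7.06 /M/d at 2.50 d, and each of these carries the scatter of its reading. Their mean, 6.81 /M/d, is K, a pseudo-second-order constant: the reciprocal of the fraction of substrate left, less one, per molar day. The first birch reading gives less, 5.26 /M/d, so K is a late-time reading.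

Birch at its third reading stands at 0.70 M times 2.50 d, while the flask stands at 0.50 M times 3.0 d, which is 0.857 of the birch product. Because of that smaller product, this reckoning leaves 8.91% substrate in the flask, more than the 8.0% read in birch, despite the longer time. It also takes c_partner as dissolved gas standing near 0.16 M.

The forecast gives 9.5% substrate, 90% product and 0.45 M coupling partner, with the words: "The coupling partner was not charged, so I assume it forms one-to-one with product". The two reckonings part on the partner.

The flask gives 9.17% substrate, 90.8% product and 0.159 M coupling partner, while its product stands at 0.454 M. The flask's own K is 6.60 /M/d.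

    gas ⇌ coupling partner, rate k1*(csat - [coupling partner]) (kL = 1.20 /h)
    substrate + coupling partner → product, rate k2*[substrate]^2*[coupling partner] (k = 1.80 /M²/h)

The neighbouring flask, charged with 0.12 M of substrate, also stands for 3.0 d, and K leaves 29.0% there. That flask holds 29.0% substrate, 71.0% product and 0.160 M coupling partner.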